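**Retrosynthetic overview**

1. The route rests on the O6–C6–C7–C8–O8 array of the ten-membered carbocycle (C1–C10): with C6 and C8 both ketones, C7 (bearing the C11–C12 acetate arm) is a β-dicarbonyl carbon that epimerises, so the ring can be built without control at C6–C8 and the triad set afterwards.
2. Key disconnection: the γ-lactone ring (O6–C12) and the C6/C7 centres come from the macrocyclic 6,8-dione by a ketoreductase dynamic reduction at C6; C8, C13 and the O8 ester follow on the lactone.
3. Carbocycle: RCM at C1=C10 of the open-chain 2-substituted 1,3-diketone; the arm goes on C7 (C7–C11) only at the dione level, so that no C6 or C8 alcohol can lactonise onto C12 early and without control.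
4. Open chain: C8–C9 by indium allylation of a C8 ynal with a 2-(silyloxymethyl)allyl bromide (C9, C10, C14); C7–C8 by formylation of a terminal alkyne (C5–C7 from propargyl bromide); O6 by ynone hydration; C4 by Evans alkylation of a hex-5-enoyl imide (C1–C4, C15).
5. Ring order: ten-membered carbocycle first (step 12), γ-lactone second (step 13).

Key step: step 13

Remark: locants are germacrane locants (ring C1–C10, C14 on C10, C15 on C4, C11–C13 on C7); the C1=C10 olefin is E by CIP because C14 carries oxygen, which means ring carbons C2 and C9 are cis; TBS = tert-butyldimethylsilyl, TES = triethylsilyl; both ketoreductases are assumed to be found by screening commercial panels.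

**Route**

Step 1
Reactants: 1 hex-5-enoyl chloride; 2 (R)-4-benzyloxazolidin-2-one
Product: 3 (R)-4-benzyl-3-(hex-5-enoyl)oxazolidin-2-one
Conditions: 2, n-BuLi, THF, −78 °C; then 1, −78 → 0 °C
Reagents that add atoms: none
Why: N-acylation of the lithiated Evans oxazolidinone by an acid chloride is the standard loading of the auxiliary and creates no stereocentre.

Step 2
Reactants: 3 (R)-4-benzyl-3-(hex-5-enoyl)oxazolidin-2-one; 4 propargyl bromide
Product: 5 (R)-4-benzyl-3-[(S)-2-(prop-2-yn-1-yl)hex-5-enoyl]oxazolidin-2-one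
Conditions: NaHMDS, THF, −78 °C; 4 (3 equiv), −78 → −45 °C
Reagents that add atoms: none
Why: Evans asymmetric alkylation, in which the chelated (Z)-sodium enolate is shielded on one face by the benzyl group of the (R)-auxiliary so that the propargylic bromide adds from the other face and sets C4 as (S) (propargyl CH2 = C5, butenyl chain = C3–C1).

Step 3
Reactants: 5 (R)-4-benzyl-3-[(S)-2-(prop-2-yn-1-yl)hex-5-enoyl]oxazolidin-2-one
Product: 6 (S)-2-(prop-2-yn-1-yl)hex-5-en-1-ol
Conditions: LiBH4, MeOH (1 equiv), Et2O, 0 °C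
Reagents that add atoms: none
Why: Reductive cleavage of the N-acyl oxazolidinone with LiBH4 gives the primary alcohol (future O15) without touching alkyne or alkene and without epimerising C4, and returns the auxiliary.

Step 4
Reactants: 6 (S)-2-(prop-2-yn-1-yl)hex-5-en-1-ol
Product: 7 (S)-tert-butyldimethyl{[2-(prop-2-yn-1-yl)hex-5-en-1-yl]oxy}silane
Conditions: TBSCl, imidazole, DMF, 0 °C → rt
Reagents that add atoms: tert-butyldimethylsilyl chloride, CC(C)(C)[Si](C)(C)Cl
Why: Standard imidazole-promoted silylation of a primary alcohol, giving the O15 protecting group carried to the last step.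

Step 5
Reactants: 7 (S)-tert-butyldimethyl{[2-(prop-2-yn-1-yl)hex-5-en-1-yl]oxy}silane
Product: 8 (S)-5-[(TBS-oxy)methyl]non-8-en-2-ynal
Conditions: n-BuLi, THF, −78 °C; DMF, −78 → 0 °C; inverse quench into cold aq. KH2PO4
Reagents that add atoms: N,N-dimethylformamide, CN(C)C=O
Why: Formylation of the lithium acetylide with DMF gives the ynal and brings in C8, the buffered inverse quench sparing the sensitive aldehyde.

Step 6
Reactants: 9 2-methylenepropane-1,3-diol
Product: 10 2-[(TBS-oxy)methyl]prop-2-en-1-ol
Conditions: NaH (1.0 equiv), THF, 0 °C → rt; TBSCl (1.0 equiv)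
Reagents that add atoms: tert-butyldimethylsilyl chloride, CC(C)(C)[Si](C)(C)Cl
Why: Monosilylation of a symmetrical diol through its sparingly soluble monosodium alkoxide (McDougal procedure) should favour the mono-ether.

Step 7
Reactants: 10 2-[(TBS-oxy)methyl]prop-2-en-1-ol
Product: 11 {[2-(bromomethyl)prop-2-en-1-yl]oxy}(tert-butyl)dimethylsilane
Conditions: PPh3, CBr4, CH2Cl2, 0 °C
Reagents that add atoms: carbon tetrabromide, BrC(Br)(Br)Br
Why: Appel bromination converts the primary allylic alcohol into the bromide under neutral conditions that keep the silyl ether.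

Step 8
Reactants: 8 (S)-5-[(TBS-oxy)methyl]non-8-en-2-ynal; 11 {[2-(bromomethyl)prop-2-en-1-yl]oxy}(tert-butyl)dimethylsilane
Product: 12 (8S)-2,8-bis[(TBS-oxy)methyl]dodeca-1,11-dien-5-yn-4-ol (both C4 epimers)
Conditions: In powder, THF/H2O (3:1), rt
Reagents that add atoms: none
Why: Indium Barbier allylation adds the allyl unit 1,2 to the aldehyde and forms C8–C9; the allyl unit is symmetrical so no regiochemistry arises, and the carbinol epimers do not matter because the centre is oxidised in the next step.

Step 9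
Reactants: 12 (8S)-2,8-bis[(TBS-oxy)methyl]dodeca-1,11-dien-5-yn-4-ol
Product: 13 (S)-2,8-bis[(TBS-oxy)methyl]dodeca-1,11-dien-5-yn-4-one
Conditions: Dess–Martin periodinane, CH2Cl2, 0 °C → rt
Reagents that add atoms: none
Why: Dess–Martin oxidation of the propargylic alcohol gives the ynone without base, so the β,γ-olefin next to the new ketone should stay in place.

Step 10
Reactants: 13 (S)-2,8-bis[(TBS-oxy)methyl]dodeca-1,11-dien-5-yn-4-one
Product: 15 (S)-2,8-bis[(TBS-oxy)methyl]dodeca-1,11-diene-4,6-dione, via enaminone 14 (not isolated)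
Conditions: Et2NH (1.5 equiv), EtOH, 0 °C → rt; then AcOH/NaOAc buffer (pH 4.5), THF/H2O, rt → 40 °C
Reagents that add atoms: water, O
Why: Conjugate addition of the secondary amine to the ynone puts nitrogen on the β-carbon (C6), and mild acidic hydrolysis of the vinylogous amide, at a pH the primary silyl ethers tolerate, amounts to a regiospecific hydration to the 1,3-diketone.

Step 11
Reactants: 15 (S)-2,8-bis[(TBS-oxy)methyl]dodeca-1,11-diene-4,6-dione; 16 methyl bromoacetate
Product: 17 methyl 2-{(8S)-2,8-bis[(TBS-oxy)methyl]-4,6-dioxododeca-1,11-dien-5-yl}acetate (both C5 epimers)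
Conditions: K2CO3, acetone, rt; 16 (1.05 equiv)
Reagents that add atoms: none
Why: C-alkylation of an open-chain β-diketone enolate with a bromoacetate is standard; carbonate deprotonates only the carbon between the carbonyls (C7), so the allylic C9 position and the β,γ-olefin are not disturbed, and the new centre is left as a mixture on purpose.

Step 12
Reactants: 17 methyl 2-{(8S)-2,8-bis[(TBS-oxy)methyl]-4,6-dioxododeca-1,11-dien-5-yl}acetate
Product: 18 methyl (4S)-14,15-bis(TBS-oxy)-6,8-dioxo-13-norgermacr-1(10)-en-12-oate (ten-membered ring dione with CH2CO2Me on C7; C7 epimers; C2 and C9 cis)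
Conditions: Hoveyda–Grubbs II (10 mol%, in portions), 1,4-benzoquinone (20 mol%), toluene (1 mM), 80 °C, argon sparge
Reagents that add atoms: none
Why: Ring-closing metathesis, in which the ruthenium alkylidene loads on the monosubstituted olefin and closes onto the 1,1-disubstituted one to give a trisubstituted cycloalkene that is not readily reopened; four sp2 ring carbons lower the transannular strain, the ring-cis olefin (C2/C9 cis) is the less strained and expected geometry, and high dilution with benzoquinone should hold back oligomers and olefin migration.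

Step 13
Reactants: 18 methyl (4S)-14,15-bis(TBS-oxy)-6,8-dioxo-13-norgermacr-1(10)-en-12-oate
Product: 20 (4S,6R,7S)-14,15-bis(TBS-oxy)-8-oxo-13-norgermacr-1(10)-en-6,12-olide (trans-fused γ-lactone), via hydroxy ester 19 (not isolated)
Conditions: ketoreductase (panel hit), NADP+ (cat.), i-PrOH (10% v/v), potassium phosphate buffer pH 7.0, MgSO4 (2 mM), DMSO (10% v/v), 30 °C; then extraction and cat. PPTS, CH2Cl2, rt to complete lactonisation
Reagents that add atoms: none
Why: At pH 7 the C7 epimers of 18 interconvert through the enol of the 6,8-dione (the ring disfavours a planar chelated enol, so the reducible diketo forms should dominate), the enzyme binds one epimer, and NADPH delivers hydride to one face of the C6 carbonyl to give hydroxy ester 19. The closest known reaction type is the ketoreductase dynamic kinetic resolution of 2-substituted 1,3-diketones and β-keto esters, applied here to a ten-membered ring dione. The γ-lactone ring closes by 5-exo-trig acyl substitution of the new C6 hydroxyl on the C12 methyl ester with loss of methanol, which gives the trans-fused lactone and removes C7 from the β-dicarbonyl so that it no longer epimerises at a useful rate. C6 (R) is set by the face of hydride transfer fixed in the active site, and C7 (S) by the enzyme turning over only one epimer while the other is fed back through the enol. The step needs site selectivity (C6 over C8), face selectivity and epimer selectivity; the substrate secures only the mobility of C7 and offers two differently flanked carbonyls (the C5H2–C4H branch against the allylic C9H2), so all three rest on the pocket of the enzyme chosen from the panel. Isopropanol regenerates NADPH, and the neutral conditions should leave the β,γ-unsaturated C8 ketone and the silyl ethers untouched.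

Step 14
Reactants: 20 (4S,6R,7S)-14,15-bis(TBS-oxy)-8-oxo-13-norgermacr-1(10)-en-6,12-olide
Product: 21 (4S,6R,7R,8R)-14,15-bis(TBS-oxy)-8-hydroxy-13-norgermacr-1(10)-en-6,12-olide (H-6/H-7 trans; H-7/H-8 cis)
Conditions: second ketoreductase (panel hit), NADP+ (cat.), i-PrOH (10% v/v), phosphate buffer pH 7.0, DMSO (10% v/v), 30 °C
Reagents that add atoms: none
Why: Enzymatic ketone reduction with catalyst control, the enzyme delivering hydride to the C8 face on the side of H-7 to set C8 as (R); only one ketone is left, and C7, now α to a single carbonyl, should not epimerise at pH 7.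

Step 15
Reactants: 21 (4S,6R,7R,8R)-14,15-bis(TBS-oxy)-8-hydroxy-13-norgermacr-1(10)-en-6,12-olide
Product: 22 (4S,6R,7S,8R)-14,15-bis(TBS-oxy)-8-(TES-oxy)-13-norgermacr-1(10)-en-6,12-olide
Conditions: TESCl, imidazole, DMF, 0 °C
Reagents that add atoms: chlorotriethylsilane, CC[Si](CC)(CC)Cl
Why: Silylation under weakly basic conditions masks O8 so that its alkoxide cannot translactonise to an 8,12-olide during the enolate step.

Step 16
Reactants: 22 (4S,6R,7S,8R)-14,15-bis(TBS-oxy)-8-(TES-oxy)-13-norgermacr-1(10)-en-6,12-olide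
Product: 25 (4S,6R,7S,8R)-14,15-bis(TBS-oxy)-8-(TES-oxy)germacra-1(10),11(13)-dien-6,12-olide, via Mannich base 23 (not isolated), via ammonium iodide 24 (not isolated)
Conditions: LDA, THF, −78 °C; Eschenmoser's salt, −78 °C → rt; then MeI, MeOH, rt; then NaHCO3, CH2Cl2/H2O, rt
Reagents that add atoms: Eschenmoser's salt (N,N-dimethylmethyleneiminium iodide), C=[N+](C)C.[I-]
Why: Mannich reaction of the lactone enolate with Eschenmoser's salt, quaternisation and base-induced loss of trimethylamine is the standard α-methylenation of γ-lactones and brings in C13; the lactone is the only enolisable carbonyl left and C7 is not touched.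

Step 17
Reactants: 25 (4S,6R,7S,8R)-14,15-bis(TBS-oxy)-8-(TES-oxy)germacra-1(10),11(13)-dien-6,12-olide
Product: 26 (4S,6R,7R,8R)-14,15-bis(TBS-oxy)-8-hydroxygermacra-1(10),11(13)-dien-6,12-olide
Conditions: PPTS (cat.), MeOH/CH2Cl2 (1:1), 0 °C, monitored
Reagents that add atoms: none
Why: Acid-catalysed methanolysis removes the triethylsilyl ether much faster than the primary tert-butyldimethylsilyl ethers, and the cold, weakly acidic medium should not open or move the lactone.

Step 18
Reactants: 26 (4S,6R,7R,8R)-14,15-bis(TBS-oxy)-8-hydroxygermacra-1(10),11(13)-dien-6,12-olide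
Product: 27 (4S,6R,7S,8R)-14,15-bis(TBS-oxy)-8-(methacryloyloxy)germacra-1(10),11(13)-dien-6,12-olide
Conditions: methacrylic anhydride, Et3N, DMAP (cat.), CH2Cl2, 0 °C → rt
Reagents that add atoms: methacrylic anhydride, C=C(C)C(=O)OC(=O)C(C)=C
Why: DMAP-catalysed acylation of the secondary alcohol proceeds with retention at C8 and should outrun base-mediated lactone migration.

Step 19
Reactants: 27 (4S,6R,7S,8R)-14,15-bis(TBS-oxy)-8-(methacryloyloxy)germacra-1(10),11(13)-dien-6,12-olide
Product: 28 (4S,6R,7S,8R)-14,15-dihydroxy-8-(methacryloyloxy)germacra-1(10),11(13)-dien-6,12-olide (target)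
Conditions: HF·pyridine, pyridine, THF, 0 °C → rt
Reagents that add atoms: none
Why: Buffered HF·pyridine desilylation frees O14 and O15 under acidic fluoride conditions that avoid acyl migration, lactone opening and Michael addition to the two acrylate units.

**Compound list**

1 | hex-5-enoyl chloride | C=CCCCC(=O)Cl | starting material
2 | (R)-4-benzyloxazolidin-2-one | O=C1N[C@H](Cc2ccccc2)CO1 | starting material
3 | (R)-4-benzyl-3-(hex-5-enoyl)oxazolidin-2-one | C=CCCCC(=O)N1[C@H](Cc2ccccc2)COC1=O | intermediate
4 | propargyl bromide (3-bromoprop-1-yne) | C#CCBr | starting material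
5 | (R)-4-benzyl-3-[(S)-2-(prop-2-yn-1-yl)hex-5-enoyl]oxazolidin-2-one | C=CCC[C@H](C(=O)N1[C@H](Cc2ccccc2)COC1=O)CC#C | intermediate
6 | (S)-2-(prop-2-yn-1-yl)hex-5-en-1-ol | C=CCC[C@H](CO)CC#C | intermediate
7 | (S)-tert-butyldimethyl{[2-(prop-2-yn-1-yl)hex-5-en-1-yl]oxy}silane | C=CCC[C@H](CO[Si](C)(C)C(C)(C)C)CC#C | intermediate
8 | (S)-5-[(TBS-oxy)methyl]non-8-en-2-ynal | C=CCC[C@H](CO[Si](C)(C)C(C)(C)C)CC#CC=O | intermediate
9 | 2-methylenepropane-1,3-diol | C=C(CO)CO | starting material
10 | 2-[(TBS-oxy)methyl]prop-2-en-1-ol | C=C(CO)CO[Si](C)(C)C(C)(C)C | intermediate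
11 | {[2-(bromomethyl)prop-2-en-1-yl]oxy}(tert-butyl)dimethylsilane | C=C(CBr)CO[Si](C)(C)C(C)(C)C | intermediate
12 | (8S)-2,8-bis[(TBS-oxy)methyl]dodeca-1,11-dien-5-yn-4-ol, both C4 epimers | C=CCC[C@H](CO[Si](C)(C)C(C)(C)C)CC#CC(O)CC(=C)CO[Si](C)(C)C(C)(C)C | intermediate
13 | (S)-2,8-bis[(TBS-oxy)methyl]dodeca-1,11-dien-5-yn-4-one | C=CCC[C@H](CO[Si](C)(C)C(C)(C)C)CC#CC(=O)CC(=C)CO[Si](C)(C)C(C)(C)C | intermediate
14 | (5E,8S)-6-(diethylamino)-2,8-bis[(TBS-oxy)methyl]dodeca-1,5,11-trien-4-one | C=CCC[C@H](CO[Si](C)(C)C(C)(C)C)C/C(N(CC)CC)=C\C(=O)CC(=C)CO[Si](C)(C)C(C)(C)C | intermediate (not isolated)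
15 | (S)-2,8-bis[(TBS-oxy)methyl]dodeca-1,11-diene-4,6-dione | C=CCC[C@H](CO[Si](C)(C)C(C)(C)C)CC(=O)CC(=O)CC(=C)CO[Si](C)(C)C(C)(C)C | intermediate
16 | methyl bromoacetate | COC(=O)CBr | starting material
17 | methyl 2-{(8S)-2,8-bis[(TBS-oxy)methyl]-4,6-dioxododeca-1,11-dien-5-yl}acetate, both C5 epimers | C=CCC[C@H](CO[Si](C)(C)C(C)(C)C)CC(=O)C(CC(=O)OC)C(=O)CC(=C)CO[Si](C)(C)C(C)(C)C | intermediate
18 | methyl (4S)-14,15-bis(TBS-oxy)-6,8-dioxo-13-norgermacr-1(10)-en-12-oate (7-(methoxycarbonylmethyl)cyclodec-1(10)-ene-6,8-dione, C7 epimers, C2 and C9 cis) | COC(=O)CC1C(=O)C/C(CO[Si](C)(C)C(C)(C)C)=C\CC[C@H](CO[Si](C)(C)C(C)(C)C)CC1=O | intermediate (key-step precursor)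
19 | methyl (4S,6R,7S)-14,15-bis(TBS-oxy)-6-hydroxy-8-oxo-13-norgermacr-1(10)-en-12-oate | COC(=O)C[C@@H]1C(=O)C/C(CO[Si](C)(C)C(C)(C)C)=C\CC[C@H](CO[Si](C)(C)C(C)(C)C)C[C@H]1O | intermediate (not isolated)
20 | (4S,6R,7S)-14,15-bis(TBS-oxy)-8-oxo-13-norgermacr-1(10)-en-6,12-olide (trans-fused γ-lactone) | O=C1C/C(CO[Si](C)(C)C(C)(C)C)=C\CC[C@H](CO[Si](C)(C)C(C)(C)C)C[C@H]2OC(=O)C[C@H]12 | intermediate (key-step product)
21 | (4S,6R,7R,8R)-14,15-bis(TBS-oxy)-8-hydroxy-13-norgermacr-1(10)-en-6,12-olide | O[C@@H]1C/C(CO[Si](C)(C)C(C)(C)C)=C\CC[C@H](CO[Si](C)(C)C(C)(C)C)C[C@H]2OC(=O)C[C@H]12 | intermediate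
22 | (4S,6R,7S,8R)-14,15-bis(TBS-oxy)-8-(TES-oxy)-13-norgermacr-1(10)-en-6,12-olide | CC[Si](CC)(CC)O[C@@H]1C/C(CO[Si](C)(C)C(C)(C)C)=C\CC[C@H](CO[Si](C)(C)C(C)(C)C)C[C@H]2OC(=O)C[C@H]12 | intermediate
23 | 11-(dimethylaminomethyl) derivative of 22, C11 epimers | CC[Si](CC)(CC)O[C@@H]1C/C(CO[Si](C)(C)C(C)(C)C)=C\CC[C@H](CO[Si](C)(C)C(C)(C)C)C[C@H]2OC(=O)C(CN(C)C)[C@H]12 | intermediate (not isolated)
24 | 11-(trimethylammoniomethyl) derivative of 22, iodide, C11 epimers | CC[Si](CC)(CC)O[C@@H]1C/C(CO[Si](C)(C)C(C)(C)C)=C\CC[C@H](CO[Si](C)(C)C(C)(C)C)C[C@H]2OC(=O)C(C[N+](C)(C)C)[C@H]12.[I-] | intermediate (not isolated)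
25 | (4S,6R,7S,8R)-14,15-bis(TBS-oxy)-8-(TES-oxy)germacra-1(10),11(13)-dien-6,12-olide | CC[Si](CC)(CC)O[C@@H]1C/C(CO[Si](C)(C)C(C)(C)C)=C\CC[C@H](CO[Si](C)(C)C(C)(C)C)C[C@H]2OC(=O)C(=C)[C@H]12 | intermediate
26 | (4S,6R,7R,8R)-14,15-bis(TBS-oxy)-8-hydroxygermacra-1(10),11(13)-dien-6,12-olide | O[C@@H]1C/C(CO[Si](C)(C)C(C)(C)C)=C\CC[C@H](CO[Si](C)(C)C(C)(C)C)C[C@H]2OC(=O)C(=C)[C@H]12 | intermediate
27 | (4S,6R,7S,8R)-14,15-bis(TBS-oxy)-8-(methacryloyloxy)germacra-1(10),11(13)-dien-6,12-olide | C=C(C)C(=O)O[C@@H]1C/C(CO[Si](C)(C)C(C)(C)C)=C\CC[C@H](CO[Si](C)(C)C(C)(C)C)C[C@H]2OC(=O)C(=C)[C@H]12 | intermediate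
28 | (4S,6R,7S,8R)-14,15-dihydroxy-8-(methacryloyloxy)germacra-1(10),11(13)-dien-6,12-olide (CNP0546547.2) | C=C(C)C(=O)O[C@@H]1C/C(CO)=C\CC[C@H](CO)C[C@H]2OC(=O)C(=C)[C@H]12 | target

**Step count and risks**

Total step count: 19. Longest linear sequence: 17 steps (steps 1–5 and 8–19); steps 6 and 7 make the allyl bromide 11.

The three steps most likely to fail:

Step 13 (key step). The bis-silylated macrocycle may fit no enzyme of the panel, which would show as no turnover, reduction at C8 instead of C6, or hydride transfer to the wrong face or epimer. The fallback sets out from 17 and moves the same dynamic enzymatic reduction one step earlier, onto the open-chain 2-substituted 1,3-diketone, the substrate class for which it is best established. Reduction at C6 should give the open-chain hydroxy ester F1, which lactonises to the trans-2,3-disubstituted keto butanolide F2. Ring-closing metathesis of F2 under the conditions of step 12, now on a diene held by the lactone, returns to the route at 20.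

Step 12. Cross-metathesis between terminal olefins (oligomers) may outpace closure of the medium ring on the branched substrate, or the catalyst may move the β,γ-olefin into conjugation before it is engaged. The fallback sets out from 15 and closes the ring before the arm is attached. Metathesis of the unbranched dione 15, which lacks the tertiary C7 centre and the ester, should give the arm-free cyclodec-1(10)-ene-6,8-dione F3. C-alkylation of its potassium enolate with 16 (K2CO3, acetone, cat. NaI) returns to the route at 18.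

Step 14. The second enzyme may show poor facial selectivity at C8 or slow turnover on the lactone. The fallback sets out from 20 and uses reagent control instead: Corey–Bakshi–Shibata reduction with (S)-2-methyl-CBS-oxazaborolidine and catecholborane in toluene at −78 °C. With the branched C7 side as the large and the C9 methylene as the small substituent, the model predicts the (8R) alcohol, and catecholborane spares the ring olefin. The route is rejoined directly at 21; this fallback makes no compound outside the list (F0).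

Further compounds
F1 | step 13 | methyl (3S,4R,6S)-6-[(TBS-oxy)methyl]-3-{3-[(TBS-oxy)methyl]but-3-enoyl}-4-hydroxydec-9-enoate (open-chain hydroxy ester; germacrane C6 R, C7 S, C4 S) | C=CCC[C@H](CO[Si](C)(C)C(C)(C)C)C[C@@H](O)[C@H](CC(=O)OC)C(=O)CC(=C)CO[Si](C)(C)C(C)(C)C
F2 | step 13 | trans-4-{3-[(TBS-oxy)methyl]but-3-enoyl}-5-{(S)-2-[(TBS-oxy)methyl]hex-5-en-1-yl}dihydrofuran-2(3H)-one (open-chain keto lactone; germacrane C6 R, C7 S) | C=CCC[C@H](CO[Si](C)(C)C(C)(C)C)C[C@H]1OC(=O)C[C@@H]1C(=O)CC(=C)CO[Si](C)(C)C(C)(C)C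
F3 | step 12 | (4S)-4,10-bis[(TBS-oxy)methyl]cyclodec-1(10)-ene-6,8-dione (germacrane locants; C2 and C9 cis) | O=C1CC(=O)C/C(CO[Si](C)(C)C(C)(C)C)=C\CC[C@H](CO[Si](C)(C)C(C)(C)C)C1
F0 | step 14 | none | none
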